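All constants were chosen freely, and the outcome is calculated.

The ratio I carried was the pace a flask demands, one charge per run time, divided by the top pace of the catalyst.

the same everywhere: substrate 0.10 M; free catalyst 17 mol%

|  | coupling partner | time | remark |
|---|---|---|---|
| Tuesday's | 1.50 equiv | 8.0 min | a closed flask charged with all of it at once and left for 8.0 min |
| Friday's | 1.50 equiv |  | one stirred flow tank at steady state, fed with the mixture as stated, mean residence time 8.0 min |
| Monday's | 1.50 equiv |  | one stirred flow tank at steady state, fed with the mixture as stated, mean residence time 40.0 min |
| Thursday's | 1.50 equiv (fed, over 6.40 min) | 8.0 min | a stirred flask in which coupling partner is dosed at a steady rate over 6.40 min without added volume, worked up at 8.0 min |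

    coupling partner + free catalyst → catalyst intermediate A (k1 = 0.32 L mol⁻¹ s⁻¹)
    substrate + catalyst intermediate A → catalyst intermediate B (k2 = 5.7 L mol⁻¹ s⁻¹)
    catalyst intermediate B → catalyst intermediate C (k3 = 3.1 s⁻¹)
    catalyst intermediate C → released group + catalyst intermediate D (k4 = 0.056 s⁻¹)
    catalyst intermediate D → free catalyst + target (k5 = 0.019 s⁻¹)
    substrate + target → side product (k6 = 0.036 L mol⁻¹ s⁻¹)
    coupling partner + free catalyst + target → free catalyst + over-reaction product (k7 = 0.17 L² mol⁻² s⁻¹)

- percent here means substrate units held: one side product counts as two
- the stated concentrations are those of everything mixed, before any reaction; amounts are the same in each set-up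
- the feed brings no volume worth counting
- run time (Tuesday's): 8.0 min

* order of the set-ups by the amount of target at the outlet or at the end, in percent of the substrate put in, highest first (Tuesday's / Friday's / Monday's / Thursday's)
* amount of target at the outlet or at the end, in percent of the substrate put in, Tuesday's
* amount of target at the outlet or at the end, in percent of the substrate put in, Friday's
* amount of target at the outlet or at the end, in percent of the substrate put in, Monday's
* amount of target at the outlet or at the end, in percent of the substrate put in, Thursday's

Before seeing any result, I took the catalyst's round as three waits: step 1 with coupling partner at its charge, then steps 4 and 5. That made 91.3 s, and I dropped step 3 because its wait is far shorter than that of step 5. The top pace was therefore 0.112 min⁻¹ in fractions of the charge. That gave the load, the demanded pace over the top pace1.12, for Tuesday's flask, above one. On that reckoning its target had a ceiling of 89.3%. Thursday's flask has the same charge and time, but at 3.20 min no more than 0.750 of coupling partner had gone in. That made a round of at least 112 s, longer than Tuesday's at its start, so I put Thursday's flask below Tuesday's.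

Friday's tank looks nearly the same as Tuesday's flask, but it works at outlet strength throughout. If it took in more than half the substrate, coupling partner stood below one equivalent, the round lasted at least 102 s, and target stayed under 80.2%. Tuesday's flask starts at the shorter round, so I put it ahead of Friday's tank. Neither ceiling counts target lost. At charged substrate on Tuesday, step 6 halves target in 3.2 min, faster than step 7 at 27 min, and shorter than the 8.0 min run.

Monday's tank has a load of 0.224, below one. With a whole charge passing through, substrate units sitting in catalyst intermediates C and D come to 2.94%, which leaves at most 97.1%. So my reckoning gave ceilings, not central values.

The forecast gave central values: 53% for Tuesday's, 46% for Friday's, 87% for Monday's and 41% for Thursday's, in the order Monday's > Tuesday's > Friday's > Thursday's. It reasoned that “Thursday's dosing starves the loading step early on”.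

The simulation gave 55.8% for Tuesday's, 46.3% for Friday's, 82.8% for Monday's and 39.3% for Thursday's, ranked Monday's > Tuesday's > Friday's > Thursday's. In Monday's tank catalyst intermediate C stood at 0.700%, and multiplied by k4 that is a flow of 0.0235 min⁻¹ in fractions of the charge, or 0.210 of the top pace, beside the load of 0.224. Thursday's flask left until 80.0 min has a load of 0.112, lower than Monday's, yet it held 66.2% target against Monday's 82.8%.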